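## The problem

The target, 3,5-dihydroxy-2-(2,4-dihydroxy-5-methoxyphenyl)-7,8-dimethoxychromen-4-one 19, is a flavonol: a benzopyranone (rings A and C) carrying aryl ring B at C2. It has no stereocenter, so the whole difficulty is regiochemical: seven oxygens must be placed and told apart as four free hydroxyls (C3, C5, C2', C4') and three methyl ethers (C7, C8, C5'). Classical closures of ring C start from a 2-hydroxyaryl ketone, here a 2-hydroxy-3,4,6-trimethoxyphenyl ketone, whose two ortho oxygens must be distinguished (5,7,8- against 5,6,7-oxygenation) and whose 6'-methoxychalcones give aurones in the Algar–Flynn–Oyamada oxidation. The 3-hydroxypyranone enol and the resorcinol-type ring B are oxidised easily in basic, aerated media, so the hydroxyls should stay masked until the end. The C5 hydroxyl can be told from the C7 and C8 methoxyls only because it is peri to the C4 carbonyl. The feature that opens a different route is the O1–C8a bond, which joins the ring C enol oxygen to a ring A carbon that, in a 2,4,5-trimethoxyphenyl ketone, is the only hydrogen-bearing ortho carbon of an easily oxidised 1,2,4-trioxygenated ring, so ring A can be bought without an ortho hydroxyl. Ring B has the same 2,4,5-trioxygenation pattern and its own free ortho C–H (C6'), so only the protecting groups can tell the two rings apart in an oxidative closure, and the ring B hydroxyls must therefore be electron-withdrawing esters.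

## Retrosynthesis

**19 back to 16 (unmasking).** The two aryl pivalates of 18 are cut last, because methanolysis releases only a volatile ester beside the polar target. Before that, 18 comes from 16 by cleaving the 3-O-benzyl and 5-O-methyl ethers. Both flank the C4 carbonyl, so one chelating Lewis acid (BCl3) should remove both and leave the 7-, 8- and 5'-methyl ethers. Benzyl is chosen for the C3 oxygen because it survives enolate chemistry and the anode and needs neither base nor oxidant for removal. This order keeps ring B acylated, and so free of boron-binding phenols, during the Lewis acid step.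

**16 back to 15 (O1–C8a, the key cut).** Cutting O1–C8a of chromone 16 gives the 2-benzyloxy-1,3-diaryl-1,3-diketone 15. The neighbouring cut at O1–C2 is the classical one, but it needs the tetraoxygenated ortho-hydroxy ring A and its regiochemical problem. The O1–C8a cut needs only a C–H bond on a 2,4,5-trimethoxyphenyl ring. Compound 15 is acyclic, is assembled from two simple aryl carbonyl units, and already holds every oxygen of the target. The forward reaction must remove two hydrogens (the enol O–H or C3–H, and C8a–H) and form one C–O bond, on ring A and not on ring B.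

**15 back to 6 and 14 (C2–C3).** The bond between the benzyloxy-bearing carbon and the ring B carbonyl is cut to ketone 6 (nucleophile) and acid chloride 14 (electrophile). The opposite polarity would need a ring B ketone with an ortho-pivaloyloxy group, whose enolate is set up for Baker–Venkataraman acyl transfer, so the enolate is placed on the ring A side. The forward reaction has to acylate on carbon and must not disturb the pivalates, which calls for soft enolisation with a magnesium Lewis acid and an amine base.

**6 back to 3 and 2, and 2 back to 1 (C4–C4a).** Ketone 6 is cut between the carbonyl carbon and ring A to aryl bromide 3 and Weinreb amide 2, which is made from benzyloxyacetyl chloride 1. A Friedel–Crafts acylation with 1 would form the same bond, but α-alkoxyacylium ions lose CO and Lewis acids cleave benzyl ethers. Bromine–lithium exchange (aryllithium 4) and single addition through chelate 5 avoid both problems and fix the position of the carbonyl.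

**14 back to 7 (ring B).** Acid chloride 14 comes from acid 13, and 13 from aldehyde 12 by Pinnick oxidation, which tolerates the esters. Aldehyde 12 is the bis-pivalate of 11. The 2,4-dihydroxy-5-methoxy pattern of 11 is obtained by formylating 4-methoxyresorcinol 9 at its only unhindered, doubly activated position. Diol 9 is the Dakin-type oxidation product of isovanillin 7 (through formate 8). The formyl carbon of 7 is thus exchanged for oxygen and a new formyl group is introduced via iminium salt 10. Every step is a standard arene functional-group operation.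

## Roads not taken

Alternative 1: The cut is C3–C4. The dialdehyde 2-{1-[2,4-bis(benzyloxy)-5-methoxyphenyl]-2-oxoethoxy}-3,4,6-trimethoxybenzaldehyde A2 would be closed with SmI2 by ketyl–aldehyde pinacol coupling to the cis-3,4-diol, the 2,3-trans-3,4-cis chromane-3,4-diol A1.
- Merits: the reductive coupling is a well-known reaction type, uses no oxidant near the electron-rich rings, and the samarium chelate should give the cis diol reliably.
- Weak points: A1 lies four electrons below the flavonol, so the diol must be oxidised to the ketone and C2–C3 dehydrogenated, and three stereocenters are made only to be destroyed. A2 contains an α-aryl-α-aryloxy aldehyde that enolises and eliminates phenoxide easily. Its ring A half is the tetraoxygenated salicylaldehyde whose regiochemistry the chosen plan avoids, and the O1–C2 ether must be made by alkylating a doubly ortho-substituted phenol.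
- Comparison: this road is stronger in one respect, since its key step is precedented and the anodic closure is not. Against that the chosen plan sets direct arrival at the chromone oxidation level, a commercial ring A, and no stereochemical ballast.

Alternative 2: The cuts are C4–C4a, C3–C4 and O1–C2, with CO as C4. The iodophenol 2-iodo-3,5,6-trimethoxyphenol A4, CO and the alkyne 1,5-bis(benzyloxy)-2-ethynyl-4-methoxybenzene A5 would couple under PdCl2(PPh3)2 (carbonylative Sonogashira reaction), and the phenol would then add to the ynone to give flavone A3.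
- Merits: this is the most convergent of the four plans, and the reaction type is established for flavones; in both respects it is better than the chosen plan.
- Weak points: A4 is a tetraoxygenated iodophenol with iodine between hydroxyl and methoxyl, which needs several regiocontrolled steps, and A5 needs an aldehyde-to-alkyne homologation on ring B. The ynone can close 5-exo to an aurone. A3 lacks the C3 oxygen, so a late C3 hydroxylation (for example with dimethyldioxirane) must be run on a flavone with two electron-rich rings.
- Comparison: the chosen plan carries the C3 oxygen from the start in the benzyloxyacetyl unit and buys ring A with the correct pattern. It pays for this with an unprecedented key step.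

Alternative 3: The cut is C5–C4a, with ring A built from a squarate-derived cyclobutenone. Heating the 4-hydroxycyclobutenone A7, a 2-aryl-3-benzyloxy-4-pyranone carrying the 1-hydroxy-2-methoxy-4-oxocyclobutenyl group at C6, would open it to a dienylketene. 6π-Electrocyclisation (Moore rearrangement) then gives the 5,8-hydroquinone A6.
- Merits: the oxygenation pattern of ring A is set without ambiguity. The C5 hydroxyl arrives free and hydrogen-bonded, so no late selective demethylation is needed and C8–OH can be methylated selectively. This is a real advantage over the chosen plan, which depends on the selectivity of BCl3.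
- Weak points: the pyranone half of A7 must be made fully substituted, metalated at C6 and added regioselectively to a squarate ester. Hydroquinone A6 is prone to air oxidation at its quinol ring. Three benzyl ethers then need hydrogenolysis.
- Comparison: this road builds two rings from scratch, whereas the chosen plan uses two intact commercial arenes and closes one ring.

Key step: step 9

Remark on the chemistry: 1-bromo-2,4,5-trimethoxybenzene 3 is taken as the commercial form of the 2,4,5-trimethoxyphenyl unit, and diketone 15 is written as the diketo tautomer, whose single center is racemic and becomes sp2 in step 9.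

## Route

Step 1
Reactants: 1 benzyloxyacetyl chloride
Product: 2 2-(benzyloxy)-N-methoxy-N-methylacetamide
Conditions: MeNHOMe·HCl, Et3N, CH2Cl2, 0 °C to rt
Reagents that add atoms: N,O-dimethylhydroxylamine hydrochloride, CNOC.Cl
Why: N-acylation of the hydroxylamine by the acid chloride gives the Weinreb amide; the benzyl ether is inert under these conditions.

Step 2
Reactants: 3 1-bromo-2,4,5-trimethoxybenzene; 2 2-(benzyloxy)-N-methoxy-N-methylacetamide
Product: 6 2-(benzyloxy)-1-(2,4,5-trimethoxyphenyl)ethan-1-one, via (2,4,5-trimethoxyphenyl)lithium 4 (not isolated), via lithium hemiaminal alkoxide 5 (not isolated)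
Conditions: n-BuLi, THF, −78 °C; then 2, −78 to 0 °C; then 1 M HCl
Reagents that add atoms: none
Why: Bromine–lithium exchange followed by Weinreb ketone synthesis; the chelated adduct 5 persists until the acidic quench, so the aryllithium adds only once, and the carbonyl position on ring A is fixed by the bromide.

Step 3
Reactants: 7 isovanillin (3-hydroxy-4-methoxybenzaldehyde)
Product: 9 4-methoxybenzene-1,3-diol, via 3-hydroxy-4-methoxyphenyl formate 8 (not isolated)
Conditions: mCPBA, CH2Cl2, 0 °C to rt; then MeOH, HCl (cat.), rt
Reagents that add atoms: meta-chloroperoxybenzoic acid, OOC(=O)c1cccc(Cl)c1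
Why: Dakin-type Baeyer–Villiger oxidation, in which the aryl group activated by the para methoxyl migrates in preference to hydrogen; acid-catalysed methanolysis of formate 8 keeps the electron-rich diol away from basic, aerated conditions.

Step 4
Reactants: 9 4-methoxybenzene-1,3-diol
Product: 11 2,4-dihydroxy-5-methoxybenzaldehyde, via aryl iminium chloride 10 (not isolated)
Conditions: POCl3, DMF, MeCN, 0 °C to rt; then H2O, 50 °C
Reagents that add atoms: N,N-dimethylformamide, CN(C)C=O; water, O
Why: Vilsmeier–Haack formylation at C6 of 9, the unhindered position para to one hydroxyl and ortho to the other, as in the formylation of resorcinol; hydrolysis of iminium salt 10 releases the aldehyde.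

Step 5
Reactants: 11 2,4-dihydroxy-5-methoxybenzaldehyde
Product: 12 5-methoxy-2,4-bis(pivaloyloxy)benzaldehyde [4-formyl-6-methoxy-1,3-phenylene bis(2,2-dimethylpropanoate)]
Conditions: PivCl, Et3N, DMAP (cat.), CH2Cl2, 0 °C to rt
Reagents that add atoms: pivaloyl chloride, CC(C)(C)C(Cl)=O
Why: DMAP-catalysed O-acylation of both phenols, with excess reagent for the hydrogen-bonded 2-hydroxyl; the bulky pivalates resist acyl transfer and later make ring B electron-poor.

Step 6
Reactants: 12 5-methoxy-2,4-bis(pivaloyloxy)benzaldehyde
Product: 13 5-methoxy-2,4-bis(pivaloyloxy)benzoic acid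
Conditions: NaClO2, NaH2PO4, 2-methyl-2-butene, t-BuOH/H2O, rt
Reagents that add atoms: sodium chlorite, [Na+].[O-]Cl=O
Why: Pinnick oxidation at about pH 4 converts the aldehyde to the acid without hydrolysing aryl esters; the alkene removes HOCl.

Step 7
Reactants: 13 5-methoxy-2,4-bis(pivaloyloxy)benzoic acid
Product: 14 5-methoxy-2,4-bis(pivaloyloxy)benzoyl chloride
Conditions: (COCl)2, DMF (cat.), CH2Cl2, 0 °C to rt; evaporated and used crude
Reagents that add atoms: oxalyl chloride, O=C(Cl)C(=O)Cl
Why: Acid chloride formation through the catalytic chloroiminium species; 2-acyloxybenzoyl chlorides are stable enough to be used directly.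

Step 8
Reactants: 6 2-(benzyloxy)-1-(2,4,5-trimethoxyphenyl)ethan-1-one; 14 5-methoxy-2,4-bis(pivaloyloxy)benzoyl chloride
Product: 15 2-(benzyloxy)-1-[5-methoxy-2,4-bis(pivaloyloxy)phenyl]-3-(2,4,5-trimethoxyphenyl)propane-1,3-dione (racemic, diketo form)
Conditions: MgBr2·OEt2, i-Pr2NEt, CH2Cl2, 0 °C to rt; then 1 M HCl
Reagents that add atoms: none
Why: Claisen-type C-acylation by soft enolisation: the α-benzyloxy ketone chelates MgBr2, the amine forms the magnesium enolate, and this is acylated on carbon; the mild base leaves the pivalates alone, and the new center is racemic and of no consequence.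

Step 9
Reactants: 15 2-(benzyloxy)-1-[5-methoxy-2,4-bis(pivaloyloxy)phenyl]-3-(2,4,5-trimethoxyphenyl)propane-1,3-dione
Product: 16 3-(benzyloxy)-5,7,8-trimethoxy-2-[5-methoxy-2,4-bis(pivaloyloxy)phenyl]chromen-4-one
Conditions: graphite anode, Pt cathode, undivided cell, n-Bu4NPF6 (0.1 M), HFIP/CH2Cl2 (4:1), constant current, about 2.2 F/mol, rt
Reagents that add atoms: none
Why: Proposed new method: an anodic dehydrogenative aryl C–H etherification that closes a chromone at O1–C8a with a 1,3-diketone oxygen as nucleophile, for which the closest known reaction types are the anodic dehydrogenative lactonisation of biaryl-2-carboxylic acids, the anodic closure of anilides to benzoxazoles, and the FeCl3- or Mn(OAc)3-type oxidative cyclisations in which an enol or 1,3-dicarbonyl unit attacks an electron-rich π system. At the anode in HFIP the 2,4,5-trimethoxyphenyl ring of 15, the most easily oxidised part of the molecule, should lose one electron to a radical cation that the fluorinated alcohol stabilises. The oxygen on the carbon bearing ring B (the enol OH, or the carbonyl oxygen of the diketo form followed by loss of the C3 proton) then attacks C8a in a six-membered closure, formally 6-endo-trig with respect to the C4a=C8a bond. A second one-electron oxidation and loss of the C8a proton restore the aromaticity of ring A, and the protons are reduced to H2 at the cathode, so no chemical oxidant is present. No stereocenter is formed, and the racemic center of 15 becomes the sp2 carbon C3. The step needs attack on ring A and not ring B, which have the same substitution pattern and each a free ortho C–H; the two electron-withdrawing pivalates should secure this by raising the oxidation potential of ring B. It also needs substitution at C8a–H and not at the methoxy-bearing ortho carbon, which is expected because ipso attack in a non-nucleophilic medium is reversible whereas attack at C–H is made irreversible by the second oxidation and deprotonation. Finally, closure must outrun further oxidation at C3 or of product 16, for which the charge is limited and water excluded, the pyranone oxygen of 16 being a weaker donor to ring A than an ether oxygen.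

Step 10
Reactants: 16 3-(benzyloxy)-5,7,8-trimethoxy-2-[5-methoxy-2,4-bis(pivaloyloxy)phenyl]chromen-4-one
Product: 18 3,5-dihydroxy-7,8-dimethoxy-2-[5-methoxy-2,4-bis(pivaloyloxy)phenyl]chromen-4-one, via bis(dichloroboryl) ether 17 (not isolated)
Conditions: BCl3, pentamethylbenzene, CH2Cl2, −78 to 0 °C; then H2O
Reagents that add atoms: none
Why: Chelation-controlled Lewis acid ether cleavage: BCl3 bound at the C4 carbonyl cleaves the two flanking ethers, the 3-O-benzyl (its cation trapped by pentamethylbenzene, which prevents benzylation of C6) and the peri 5-O-methyl (chloride attack on the methyl group); the 7-, 8- and 5'-methyl ethers lack this chelation and aryl pivalates are inert to BCl3 at low temperature.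

Step 11
Reactants: 18 3,5-dihydroxy-7,8-dimethoxy-2-[5-methoxy-2,4-bis(pivaloyloxy)phenyl]chromen-4-one
Product: 19 3,5-dihydroxy-2-(2,4-dihydroxy-5-methoxyphenyl)-7,8-dimethoxychromen-4-one
Conditions: K2CO3, degassed MeOH/THF, argon, rt; then 1 M HCl
Reagents that add atoms: none
Why: Base-mediated transesterification of the two aryl pivalates, which cleave at room temperature because phenoxide is a good leaving group; oxygen is excluded because flavonol anions autoxidise, and the only organic by-product is volatile.

## Compound list

1 | benzyloxyacetyl chloride | O=C(Cl)COCc1ccccc1 | starting material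
2 | 2-(benzyloxy)-N-methoxy-N-methylacetamide | CON(C)C(=O)COCc1ccccc1 | intermediate
3 | 1-bromo-2,4,5-trimethoxybenzene | COc1cc(OC)c(Br)cc1OC | starting material
4 | (2,4,5-trimethoxyphenyl)lithium (not isolated) | [Li]c1cc(OC)c(OC)cc1OC | intermediate
5 | lithium 2-(benzyloxy)-1-[methoxy(methyl)amino]-1-(2,4,5-trimethoxyphenyl)ethan-1-olate (racemic, not isolated) | [Li+].[O-]C(COCc1ccccc1)(N(C)OC)c1cc(OC)c(OC)cc1OC | intermediate
6 | 2-(benzyloxy)-1-(2,4,5-trimethoxyphenyl)ethan-1-one | COc1cc(OC)c(C(=O)COCc2ccccc2)cc1OC | intermediate
7 | isovanillin (3-hydroxy-4-methoxybenzaldehyde) | COc1ccc(C=O)cc1O | starting material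
8 | 3-hydroxy-4-methoxyphenyl formate (not isolated) | COc1ccc(OC=O)cc1O | intermediate
9 | 4-methoxybenzene-1,3-diol | COc1ccc(O)cc1O | intermediate
10 | N-[(2,4-dihydroxy-5-methoxyphenyl)methylidene]-N-methylmethanaminium chloride (not isolated) | C[N+](C)=Cc1cc(OC)c(O)cc1O.[Cl-] | intermediate
11 | 2,4-dihydroxy-5-methoxybenzaldehyde | COc1cc(C=O)c(O)cc1O | intermediate
12 | 5-methoxy-2,4-bis(pivaloyloxy)benzaldehyde | COc1cc(C=O)c(OC(=O)C(C)(C)C)cc1OC(=O)C(C)(C)C | intermediate
13 | 5-methoxy-2,4-bis(pivaloyloxy)benzoic acid | COc1cc(C(=O)O)c(OC(=O)C(C)(C)C)cc1OC(=O)C(C)(C)C | intermediate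
14 | 5-methoxy-2,4-bis(pivaloyloxy)benzoyl chloride | COc1cc(C(=O)Cl)c(OC(=O)C(C)(C)C)cc1OC(=O)C(C)(C)C | intermediate
15 | 2-(benzyloxy)-1-[5-methoxy-2,4-bis(pivaloyloxy)phenyl]-3-(2,4,5-trimethoxyphenyl)propane-1,3-dione (racemic, diketo form) | COc1cc(OC)c(C(=O)C(OCc2ccccc2)C(=O)c2cc(OC)c(OC(=O)C(C)(C)C)cc2OC(=O)C(C)(C)C)cc1OC | intermediate
16 | 3-(benzyloxy)-5,7,8-trimethoxy-2-[5-methoxy-2,4-bis(pivaloyloxy)phenyl]chromen-4-one | COc1cc(OC)c2c(=O)c(OCc3ccccc3)c(-c3cc(OC)c(OC(=O)C(C)(C)C)cc3OC(=O)C(C)(C)C)oc2c1OC | intermediate
17 | 3,5-bis(dichloroboryloxy)-7,8-dimethoxy-2-[5-methoxy-2,4-bis(pivaloyloxy)phenyl]chromen-4-one (not isolated) | COc1cc(OB(Cl)Cl)c2c(=O)c(OB(Cl)Cl)c(-c3cc(OC)c(OC(=O)C(C)(C)C)cc3OC(=O)C(C)(C)C)oc2c1OC | intermediate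
18 | 3,5-dihydroxy-7,8-dimethoxy-2-[5-methoxy-2,4-bis(pivaloyloxy)phenyl]chromen-4-one | COc1cc(O)c2c(=O)c(O)c(-c3cc(OC)c(OC(=O)C(C)(C)C)cc3OC(=O)C(C)(C)C)oc2c1OC | intermediate
19 | 3,5-dihydroxy-2-(2,4-dihydroxy-5-methoxyphenyl)-7,8-dimethoxychromen-4-one | COc1cc(-c2oc3c(OC)c(OC)cc(O)c3c(=O)c2O)c(O)cc1O | target

## Step count and risks

Total: 11 steps. Longest linear sequence: 9 steps (7 to 19, steps 3 to 11). The ring A branch (steps 1 and 2) joins at step 8.

**Step 9 (key step, proposed new method).** The most likely failure is oxidation at the C3–H/enol position, giving C3-functionalised or fragmented material, in competition with C–O closure. Further risks are reversible ipso attack that leads nowhere, and over-oxidation of the product ring A, whose C5 and C8 methoxyls are para to each other. The fallback uses known chemistry and closes O1–C2 instead. It sets out from ketone 6. Ketone-directed ortho C–H hydroxylation with Pd(OAc)2 and K2S2O8 in TFA/TFAA should oxygenate the only ortho C–H and give 2-(benzyloxy)-1-(2-hydroxy-3,4,6-trimethoxyphenyl)ethan-1-one F1. Its dianion, formed with LiN(SiMe3)2, would be acylated with acid chloride 14 in a Baker–Venkataraman-type reaction to give 2-(benzyloxy)-1-(2-hydroxy-3,4,6-trimethoxyphenyl)-3-[5-methoxy-2,4-bis(pivaloyloxy)phenyl]propane-1,3-dione F2. Acid-catalysed cyclodehydration (TsOH, toluene, heat) returns to the route at 16.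

**Step 8.** O-acylation of the enolate to an enol ester may compete. The hindered ortho-substituted acid chloride may also react slowly enough for pivaloyl transfer to interfere. The fallback sets out from 6. Silylation with TMSOTf and Et3N gives {[(Z)-2-(benzyloxy)-1-(2,4,5-trimethoxyphenyl)ethenyl]oxy}trimethylsilane F3. A Mukaiyama aldol addition to aldehyde 12 with BF3·OEt2 gives 2-(benzyloxy)-3-hydroxy-3-[5-methoxy-2,4-bis(pivaloyloxy)phenyl]-1-(2,4,5-trimethoxyphenyl)propan-1-one F4 as a diastereomer mixture. Dess–Martin oxidation returns to the route at 15.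

**Step 10.** With excess BCl3 a second methyl ether may be lost, most plausibly the crowded 8-O-methyl. The benzyl cation may also benzylate C6 if trapping is incomplete. The fallback sets out from 16. Hydrogenolysis (H2, 10% Pd/C, EtOAc) removes the benzyl group and gives 3-hydroxy-5,7,8-trimethoxy-2-[5-methoxy-2,4-bis(pivaloyloxy)phenyl]chromen-4-one F5. AlCl3 in MeCN then cleaves only the peri 5-O-methyl and returns to the route at 18.

**Step 11.** The flavonol and resorcinol anions may autoxidise during basic methanolysis, and the hindered 2'-pivalate may cleave slowly. The fallback reverses the order of unmasking and sets out from 16. Methanolysis with K2CO3 in MeOH, while the C3 and C5 oxygens are still alkylated, gives 3-(benzyloxy)-2-(2,4-dihydroxy-5-methoxyphenyl)-5,7,8-trimethoxychromen-4-one F6. BCl3 with pentamethylbenzene is then the last, acidic step and returns to the route at 19.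

**Step 3.** The free phenol of 7 may be oxidised by the peracid, or the aldehyde may be oxidised to the acid without aryl migration. The fallback sets out from 7. Benzylation (BnBr, K2CO3, DMF) gives 3-(benzyloxy)-4-methoxybenzaldehyde F7. Oxidation with mCPBA gives 3-(benzyloxy)-4-methoxyphenyl formate F8, and methanolysis gives 3-(benzyloxy)-4-methoxyphenol F9. Hydrogenolysis (H2, 10% Pd/C) returns to the route at 9.

## Further compounds

F1 | step 9 | 2-(benzyloxy)-1-(2-hydroxy-3,4,6-trimethoxyphenyl)ethan-1-one | COc1cc(OC)c(C(=O)COCc2ccccc2)c(O)c1OC
F2 | step 9 | 2-(benzyloxy)-1-(2-hydroxy-3,4,6-trimethoxyphenyl)-3-[5-methoxy-2,4-bis(pivaloyloxy)phenyl]propane-1,3-dione (racemic) | COc1cc(OC)c(C(=O)C(OCc2ccccc2)C(=O)c2cc(OC)c(OC(=O)C(C)(C)C)cc2OC(=O)C(C)(C)C)c(O)c1OC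
F3 | step 8 | {[(Z)-2-(benzyloxy)-1-(2,4,5-trimethoxyphenyl)ethenyl]oxy}trimethylsilane | C[Si](C)(C)O/C(=C\OCc1ccccc1)c1cc(OC)c(OC)cc1OC
F4 | step 8 | 2-(benzyloxy)-3-hydroxy-3-[5-methoxy-2,4-bis(pivaloyloxy)phenyl]-1-(2,4,5-trimethoxyphenyl)propan-1-one (mixture of racemic diastereomers) | COc1cc(OC)c(C(=O)C(OCc2ccccc2)C(O)c2cc(OC)c(OC(=O)C(C)(C)C)cc2OC(=O)C(C)(C)C)cc1OC
F5 | step 10 | 3-hydroxy-5,7,8-trimethoxy-2-[5-methoxy-2,4-bis(pivaloyloxy)phenyl]chromen-4-one | COc1cc(OC)c2c(=O)c(O)c(-c3cc(OC)c(OC(=O)C(C)(C)C)cc3OC(=O)C(C)(C)C)oc2c1OC
F6 | step 11 | 3-(benzyloxy)-2-(2,4-dihydroxy-5-methoxyphenyl)-5,7,8-trimethoxychromen-4-one | COc1cc(OC)c2c(=O)c(OCc3ccccc3)c(-c3cc(OC)c(O)cc3O)oc2c1OC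
F7 | step 3 | 3-(benzyloxy)-4-methoxybenzaldehyde | COc1ccc(C=O)cc1OCc1ccccc1
F8 | step 3 | 3-(benzyloxy)-4-methoxyphenyl formate | COc1ccc(OC=O)cc1OCc1ccccc1
F9 | step 3 | 3-(benzyloxy)-4-methoxyphenol | COc1ccc(O)cc1OCc1ccccc1
A1 | alternative 1 | rac-(2R,3S,4S)-2-[2,4-bis(benzyloxy)-5-methoxyphenyl]-5,7,8-trimethoxychromane-3,4-diol (2,3-trans, 3,4-cis; relative configuration) | O[C@H]1[C@@H](O)c2c(OC)cc(OC)c(OC)c2O[C@@H]1c1cc(OC)c(OCc2ccccc2)cc1OCc1ccccc1
A2 | alternative 1 | 2-{1-[2,4-bis(benzyloxy)-5-methoxyphenyl]-2-oxoethoxy}-3,4,6-trimethoxybenzaldehyde (racemic) | O=CC(Oc1c(OC)c(OC)cc(OC)c1C=O)c1cc(OC)c(OCc2ccccc2)cc1OCc1ccccc1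
A3 | alternative 2 | 2-[2,4-bis(benzyloxy)-5-methoxyphenyl]-5,7,8-trimethoxychromen-4-one | COc1cc(OC)c2c(=O)cc(-c3cc(OC)c(OCc4ccccc4)cc3OCc3ccccc3)oc2c1OC
A4 | alternative 2 | 2-iodo-3,5,6-trimethoxyphenol | Oc1c(I)c(OC)cc(OC)c1OC
A5 | alternative 2 | 1,5-bis(benzyloxy)-2-ethynyl-4-methoxybenzene | C#Cc1cc(OC)c(OCc2ccccc2)cc1OCc1ccccc1
A6 | alternative 3 | 3-(benzyloxy)-2-[2,4-bis(benzyloxy)-5-methoxyphenyl]-5,8-dihydroxy-7-methoxychromen-4-one | COc1cc(O)c2c(=O)c(OCc3ccccc3)c(-c3cc(OC)c(OCc4ccccc4)cc3OCc3ccccc3)oc2c1O
A7 | alternative 3 | 3-(benzyloxy)-2-[2,4-bis(benzyloxy)-5-methoxyphenyl]-6-(1-hydroxy-2-methoxy-4-oxocyclobut-2-en-1-yl)pyran-4-one (racemic) | COC1=CC(=O)C1(O)c1cc(=O)c(OCc2ccccc2)c(-c2cc(OC)c(OCc3ccccc3)cc2OCc2ccccc2)o1
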